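## Retrosynthetic overview

- Target 28 ⇐ diol 25 (angelate on C6–OH and silyl removal at C16 come last) ⇐ tertiary epoxy alcohol 24 ⇐ epoxy ketone 23. The C8 carbinol comes from methyl addition anti to a 6α,7α-epoxide, and C6–OH from trans-diaxial hydride opening of that epoxide.
- 23 ⇐ ring B epoxy ketone 11 + iodide 21 (C9–C11 bond by kinetic enolate alkylation on the β face). The side-chain centre C13 of 21 is set by an oxazolidinone-controlled deconjugative alkylation.
- 11 ⇐ octalin 5: the C7=C8 alkene is taken through the 7α,8α-epoxide, a selenide transposition to the Δ6-8α-ol, hydroxyl-directed epoxidation and oxidation. 5 ⇐ 3 by deletion of the C1 carbonyl.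
- 3 ⇐ 1 + 2: ring A is purchased as the enone, and ring B is closed onto it by a [4+2] cycloaddition that forms C5–C6 and C9–C10.
- Feature used: the cis ring fusion (H-5 and the C10 methyl on the same face) next to the C4 gem-dimethyl carbon, read as a cyclohexene retron C5–C6–C7=C8–C9–C10 in ring B. Ring order: A (bought), then B.

Key step: step 1

## Remarks (conventions and assumptions)

- Numbering: labdane numbers are used (ring A = C1–C5, C10; ring B = C5–C10; side chain C11–C16 with C13 the stereocentre, C14=C15 the vinyl group, C16 the CH2OH carbon). β is the face of ring B carrying H-5 and the C10 methyl group; α is the opposite face.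
- Assumption on step 1: the (S)-prolinol-derived catalyst is taken to leave open the enone face that leads to 3; if the sense of induction proves opposite, the (R)-catalyst is used unchanged otherwise.
- Assumption on conformation: cis-fused ring B intermediates are taken to react through the chair or half-chair in which C1 is axial and the C10 methyl equatorial on ring B. The alternative chair places C4 axial with one of its methyl groups pointing under ring B. The β face is therefore the open (convex) face, and the α face is screened by C1H2.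

## Route

Step 1
Reactants: 1 2,4,4-trimethylcyclohex-2-en-1-one; 2 buta-1,3-diene
Product: 3 cis-4,4,10-trimethyloctal-7-en-1-one [(4aR,8aR)-4,4,8a-trimethyl-3,4,4a,5,8,8a-hexahydronaphthalen-1(2H)-one]
Conditions: (S)-3,3-diphenyl-1-(o-tolyl)pyrrolo-oxazaborolidine from (S)-α,α-diphenylprolinol (20 mol %), AlBr3 (16 mol %), 2 (10 equiv), CH2Cl2, −40 → −10 °C, sealed vessel
Reagents that add atoms: none
Why: Proposed new method: binding of the C1 carbonyl of 1 to the boron centre of the AlBr3-activated oxazaborolidine should lower the enone LUMO enough for a concerted, asynchronous [4+2] addition of butadiene across the ring A alkene (labdane C5=C10), the very high Lewis acidity of this catalyst class compensating for the hindered β-carbon. The closest known reactions are the AlCl3-promoted additions of butadiene to 2-methyl- and 4,4-dimethylcyclohex-2-enones and the oxazaborolidinium-catalysed enantioselective Diels–Alder additions to simpler cycloalkenones; the untested element is the combination of both substituents under a chiral catalyst. Ring B is closed intermolecularly as a cyclohexene by suprafacial bonding of the two diene termini to C5 and C10 (bonds C5–C6 and C9–C10). Because both bonds form on the same face of the ring alkene, H-5 and the C10 methyl are necessarily cis, and the absolute configuration of both centres is fixed by the enone face that the catalyst leaves open. Butadiene is symmetrical, so no regio- or endo/exo-selectivity is required and enantioface selection is the only demand. C10 is quaternary and C5 is not α to the carbonyl, so the fusion cannot epimerise later.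

Step 2
Reactants: 3
Product: 5 cis-4,4,10-trimethyl-Δ7-octalin [(4aR,8aR)-1,1,4a-trimethyl-1,2,3,4,4a,5,8,8a-octahydronaphthalene], via hydrazone 4 (not isolated)
Conditions: N2H4·H2O, KOH, diethylene glycol, 130 °C then 200 °C with removal of water, under N2
Reagents that add atoms: none
Why: Wolff–Kishner reduction (Huang-Minlon procedure) removes the C1 carbonyl; neither ring-fusion centre is enolisable and the isolated alkene is inert to hydrazine and hydroxide in the absence of oxidant.

Step 3
Reactants: 5
Product: 7 7α,8α-epoxy-4,4,10-trimethyl-cis-decalin, via bromohydrin 6 (not isolated)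
Conditions: N-bromosuccinimide, THF/H2O, 0 °C; then aq NaOH, rt
Reagents that add atoms: water, O
Why: Bromohydrin formation followed by intramolecular Williamson closure: Br+ should add to the open β face, water opens anti, and ring closure with inversion gives the α-epoxide whichever trans-bromohydrin regioisomer forms, i.e. the epimer of the epoxide a peracid would give.

Step 4
Reactants: 7
Product: 9 cis-4,4,10-trimethyloctal-6-en-8α-ol, via hydroxy selenide 8 (not isolated)
Conditions: PhSeSePh, NaBH4, EtOH, reflux; then 30% H2O2, pyridine, THF, 0 °C → rt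
Reagents that add atoms: none
Why: Selenolate opening of the epoxide followed by selenoxide syn-elimination: PhSe− should open the α-epoxide trans-diaxially at C7 from the β face (entry at C8 would be syn-axial to the C10 methyl), and the selenoxide eliminates away from the carbinol to give the Δ6 allylic alcohol with the 8α C–O bond intact.

Step 5
Reactants: 9
Product: 10 6α,7α-epoxy-4,4,10-trimethyl-cis-decalin-8α-ol
Conditions: VO(acac)2 (2 mol %), t-BuOOH, toluene, 0 °C → rt
Reagents that add atoms: tert-butyl hydroperoxide, CC(C)(C)OO
Why: Vanadium-catalysed hydroxyl-directed epoxidation delivers oxygen syn to the allylic 8α-hydroxyl, which sets the C6–O bond on the α face.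

Step 6
Reactants: 10
Product: 11 6α,7α-epoxy-4,4,10-trimethyl-cis-decalin-8-one
Conditions: Dess–Martin periodinane, NaHCO3, CH2Cl2, rt
Reagents that add atoms: none
Why: Dess–Martin oxidation of the secondary alcohol under buffered, non-basic conditions leaves the epoxide and the ring fusion untouched.

Step 7
Reactants: 12 (R)-4-benzyl-1,3-oxazolidin-2-one; 13 (E)-but-2-enoic anhydride
Product: 14 (R)-4-benzyl-3-[(E)-but-2-enoyl]-1,3-oxazolidin-2-one
Conditions: LiCl, Et3N, THF, rt
Reagents that add atoms: none
Why: Lithium chloride/amine-mediated N-acylation of the oxazolidinone with the anhydride is a mild imide formation that does not migrate the crotonyl double bond.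

Step 8
Reactants: 14; 15 tert-butyl bromoacetate
Product: 17 tert-butyl (R)-3-[(R)-4-benzyl-2-oxo-1,3-oxazolidine-3-carbonyl]pent-4-enoate, via sodium dienolate 16 (not isolated)
Conditions: NaN(SiMe3)2 (1.05 equiv), THF, −78 °C; then 15, −78 °C; AcOH quench at −78 °C
Reagents that add atoms: none
Why: Auxiliary-controlled deconjugative α-alkylation: γ-deprotonation gives the chelated Z-dienolate, which is alkylated at the α-carbon on the face opposite the benzyl group, setting the future C13 centre in the same sense as standard oxazolidinone alkylations.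

Step 9
Reactants: 17
Product: 18 tert-butyl (R)-3-(hydroxymethyl)pent-4-enoate
Conditions: LiBH4, MeOH (1 equiv), Et2O, 0 °C
Reagents that add atoms: none
Why: Chemoselective borohydride reduction of the activated imide carbonyl releases the auxiliary and gives the C16 alcohol while the tert-butyl ester survives; the stereocentre is no longer α to a carbonyl.

Step 10
Reactants: 18
Product: 19 tert-butyl (R)-3-[(tert-butyldimethylsilyloxy)methyl]pent-4-enoate
Conditions: TBSCl, imidazole, DMF, rt
Reagents that add atoms: tert-butyldimethylsilyl chloride, CC(C)(C)[Si](C)(C)Cl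
Why: Silylation of the primary alcohol masks C16–OH for all later base, hydride and acylation steps.

Step 11
Reactants: 19
Product: 20 (R)-3-[(tert-butyldimethylsilyloxy)methyl]pent-4-en-1-ol
Conditions: LiAlH4, THF, 0 °C; aqueous NaOH work-up
Reagents that add atoms: none
Why: Hydride reduction of the ester to the C11 primary alcohol; the silyl ether and vinyl group are inert at 0 °C.

Step 12
Reactants: 20
Product: 21 (R)-tert-butyl{[2-(2-iodoethyl)but-3-en-1-yl]oxy}dimethylsilane
Conditions: I2, PPh3, imidazole, CH2Cl2, 0 °C → rt
Reagents that add atoms: iodine, II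
Why: Appel-type iodination converts the primary alcohol into the C11 electrophile without touching the stereocentre.

Step 13
Reactants: 11; 21
Product: 23 6α,7α-epoxy-9β-[(R)-3-(tert-butyldimethylsilyloxymethyl)pent-4-enyl]-4,4,10-trimethyl-cis-decalin-8-one (H-9 α), via lithium enolate 22 (not isolated)
Conditions: LiN(iPr)2 (1.05 equiv), THF, −78 °C; then 21 (1.5 equiv), DMPU, −78 → −20 °C
Reagents that add atoms: none
Why: Kinetic enolate alkylation: only C9 can be enolised (C7 is an oxirane carbon), and the iodide should enter on the β face, anti to both the axial C1 methylene and the epoxide oxygen, giving the 9β side chain under kinetic control.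

Step 14
Reactants: 23
Product: 24 6α,7α-epoxy-8β-methyl-9β-[(R)-3-(tert-butyldimethylsilyloxymethyl)pent-4-enyl]-4,4,10-trimethyl-cis-decalin-8α-ol
Conditions: MeLi, anhydrous CeCl3, THF, −78 °C
Reagents that add atoms: methyllithium, [Li]C
Why: Organocerium 1,2-addition: the weakly basic methylcerium reagent should not enolise C9–H and should add anti to the adjacent α-epoxide oxygen (the usual sense for cyclic α,β-epoxy ketones, reinforced by C1H2 on the α face), placing CH3 β and OH α at C8.

Step 15
Reactants: 24
Product: 25 8β-methyl-9β-[(R)-3-(tert-butyldimethylsilyloxymethyl)pent-4-enyl]-4,4,10-trimethyl-cis-decalin-6α,8α-diol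
Conditions: LiAlH4, THF, 0 °C → rt; aqueous NaOH work-up
Reagents that add atoms: none
Why: Hydride reduction of the epoxide by trans-diaxial (Fürst–Plattner) opening: hydride should enter C7 from the β face because entry at C6 would be syn-axial to both the C10 and C8 methyl groups, so the oxygen stays on C6 (α) and C7 becomes CH2.

Step 16
Reactants: 25; 26 angelic acid [(Z)-2-methylbut-2-enoic acid]
Product: 27 6α-angelate of 25 (8α-OH free; C16 silyl ether)
Conditions: 26, 2,4,6-trichlorobenzoyl chloride, Et3N, toluene, rt; then 25, 80 °C (no DMAP)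
Reagents that add atoms: none
Why: Yamaguchi esterification through the mixed anhydride acylates the secondary C6 hydroxyl while the tertiary C8 hydroxyl is inert, and omitting DMAP guards against Z→E isomerisation to the tiglate.

Step 17
Reactants: 27
Product: 28 CNP0177054.1
Conditions: HF·pyridine, pyridine, THF, 0 °C → rt
Reagents that add atoms: none
Why: Fluoride-mediated cleavage of the primary silyl ether under buffered conditions leaves the angelate, the tertiary alcohol and the vinyl group untouched.

## Compound list

1 | 2,4,4-trimethylcyclohex-2-en-1-one | CC1=CC(C)(C)CCC1=O | starting material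
2 | buta-1,3-diene | C=CC=C | starting material
3 | cis-4,4,10-trimethyloctal-7-en-1-one, (4aR,8aR) | C1[C@@]2(C)C(=O)CCC(C)(C)[C@H]2CC=C1 | intermediate
4 | hydrazone of 3 | C1[C@@]2(C)C(=NN)CCC(C)(C)[C@H]2CC=C1 | intermediate
5 | cis-4,4,10-trimethyl-Δ7-octalin, (4aR,8aR) | C1[C@@]2(C)CCCC(C)(C)[C@H]2CC=C1 | intermediate
6 | 7β-bromo-4,4,10-trimethyl-cis-decalin-8α-ol | C1[C@@]2(C)CCCC(C)(C)[C@H]2C[C@H](Br)[C@H]1O | intermediate
7 | 7α,8α-epoxy-4,4,10-trimethyl-cis-decalin | C1[C@@]2(C)CCCC(C)(C)[C@H]2C[C@H]3O[C@H]31 | intermediate
8 | 7β-(phenylselanyl)-4,4,10-trimethyl-cis-decalin-8α-ol | C1[C@@]2(C)CCCC(C)(C)[C@H]2C[C@H]([Se]c3ccccc3)[C@H]1O | intermediate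
9 | cis-4,4,10-trimethyloctal-6-en-8α-ol | C1[C@@]2(C)CCCC(C)(C)[C@H]2C=C[C@H]1O | intermediate
10 | 6α,7α-epoxy-4,4,10-trimethyl-cis-decalin-8α-ol | C1[C@@]2(C)CCCC(C)(C)[C@H]2[C@H]3O[C@H]3[C@H]1O | intermediate
11 | 6α,7α-epoxy-4,4,10-trimethyl-cis-decalin-8-one | C1[C@@]2(C)CCCC(C)(C)[C@H]2[C@H]3O[C@H]3C1=O | intermediate
12 | (R)-4-benzyl-1,3-oxazolidin-2-one | O=C1OC[C@@H](Cc2ccccc2)N1 | starting material
13 | (E)-but-2-enoic anhydride | C/C=C/C(=O)OC(=O)/C=C/C | starting material
14 | (R)-4-benzyl-3-[(E)-but-2-enoyl]-1,3-oxazolidin-2-one | C/C=C/C(=O)N1[C@H](Cc2ccccc2)COC1=O | intermediate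
15 | tert-butyl bromoacetate | BrCC(=O)OC(C)(C)C | starting material
16 | sodium (Z)-dienolate of 14 | C=C/C=C(\[O-])N1[C@H](Cc2ccccc2)COC1=O.[Na+] | intermediate
17 | tert-butyl (R)-3-[(R)-4-benzyl-2-oxo-1,3-oxazolidine-3-carbonyl]pent-4-enoate | C=C[C@H](C(=O)N1[C@H](Cc2ccccc2)COC1=O)CC(=O)OC(C)(C)C | intermediate
18 | tert-butyl (R)-3-(hydroxymethyl)pent-4-enoate | C=C[C@H](CO)CC(=O)OC(C)(C)C | intermediate
19 | tert-butyl (R)-3-[(tert-butyldimethylsilyloxy)methyl]pent-4-enoate | C=C[C@H](CO[Si](C)(C)C(C)(C)C)CC(=O)OC(C)(C)C | intermediate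
20 | (R)-3-[(tert-butyldimethylsilyloxy)methyl]pent-4-en-1-ol | C=C[C@H](CO[Si](C)(C)C(C)(C)C)CCO | intermediate
21 | (R)-tert-butyl{[2-(2-iodoethyl)but-3-en-1-yl]oxy}dimethylsilane | C=C[C@H](CO[Si](C)(C)C(C)(C)C)CCI | intermediate
22 | lithium C8=C9 enolate of 11 | [O-]C1=C[C@@]2(C)CCCC(C)(C)[C@H]2[C@H]3O[C@@H]13.[Li+] | intermediate
23 | 6α,7α-epoxy-9β-[(R)-3-(tert-butyldimethylsilyloxymethyl)pent-4-enyl]-4,4,10-trimethyl-cis-decalin-8-one | C=C[C@H](CO[Si](C)(C)C(C)(C)C)CC[C@@H]1[C@@]2(C)CCCC(C)(C)[C@H]2[C@H]3O[C@H]3C1=O | intermediate
24 | 6α,7α-epoxy-8β-methyl-8α-hydroxy analogue of 23 | C=C[C@H](CO[Si](C)(C)C(C)(C)C)CC[C@@H]1[C@@]2(C)CCCC(C)(C)[C@H]2[C@H]3O[C@H]3[C@@]1(C)O | intermediate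
25 | 6α,8α-diol (8β-methyl; 9β side chain; C16 silyl ether) | C=C[C@H](CO[Si](C)(C)C(C)(C)C)CC[C@@H]1[C@@]2(C)CCCC(C)(C)[C@H]2[C@@H](O)C[C@@]1(C)O | intermediate
26 | angelic acid, (Z)-2-methylbut-2-enoic acid | OC(=O)/C(C)=C\C | starting material
27 | 6α-angelate of 25 | C=C[C@H](CO[Si](C)(C)C(C)(C)C)CC[C@@H]1[C@@]2(C)CCCC(C)(C)[C@H]2[C@@H](OC(=O)/C(C)=C\C)C[C@@]1(C)O | intermediate
28 | CNP0177054.1 (6α-angeloyloxy-8α-hydroxy-8β-methyl-9β-[(R)-3-(hydroxymethyl)pent-4-enyl]-4,4,10-trimethyl-cis-decalin) | C=C[C@H](CO)CC[C@@H]1[C@@]2(C)CCCC(C)(C)[C@H]2[C@@H](OC(=O)/C(C)=C\C)C[C@@]1(C)O | target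

## Step count and risks

Total step count: 17. Longest linear sequence: 11 steps (steps 1–6 and 13–17; the side-chain branch, steps 7–12 then 13–17, is equally long).

Steps most likely to fail:

1. Step 1 (Proposed new method). The β-carbon of 1 is flanked by the quaternary C4 and the α-carbon carries a methyl group, so cycloaddition may be slower than butadiene oligomerisation. The α-methyl enone also lacks the α-C–H contact that normally organises such enones on the catalyst, so enantioface discrimination may be poor. Fallback: starting again from 1 and 2, the cycloaddition is run without a chiral catalyst under AlCl3 (toluene, sealed vessel, 40–70 °C), the conditions under which butadiene is known to add to methylated cyclohex-2-enones. This gives 3 as the racemate, i.e. together with its mirror image ent-cis-4,4,10-trimethyloctal-7-en-1-one F1. The enantiomers are separated by preparative chromatography on a cellulose tris(3,5-dimethylphenylcarbamate) phase, and enantiopure 3 re-enters the route at step 2.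

2. Step 13. C-alkylation of an enolate carbon next to the quaternary C10 with an unactivated primary iodide may be slow. Warming may then lead to O-alkylation, enolate decomposition through the epoxide, or proton transfer that erodes the kinetic C9 configuration. Fallback (from 11 and 20, returning at 24): the C9–C11 bond is made by aldol addition to a far more reactive electrophile. Alcohol 20 is oxidised with Dess–Martin periodinane to (R)-3-[(tert-butyldimethylsilyloxy)methyl]pent-4-enal F2. Enolate 22 adds to it at −78 °C on the β face to give the lithium aldolate of the 11-hydroxy-6α,7α-epoxy-8-ketone F3 (C11 epimers). This is treated in the same flask with methylcerium dichloride to give the 6α,7α-epoxy-8α,11-diol F4. The secondary C11 hydroxyl is converted with PhOC(S)Cl/pyridine into the C11 O-phenyl thionocarbonate F5 and removed with Bu3SnH/AIBN in toluene at 80 °C (Barton–McCombie deoxygenation), which gives 24.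

3. Step 15. If the tertiary alkoxide–aluminate reacts through the other half-chair, hydride may be delivered to the distal carbon C6 and give the 7,8-diol instead of the 6,8-diol. Fallback (from 23, returning at 25): the regiochemistry is fixed before the carbinol is built. SmI2 (THF/MeOH, −90 °C) cleaves the C7–O bond α to the carbonyl and gives the 6α-hydroxy-9β-alkyl-4,4,10-trimethyl-cis-decalin-8-one F6. Excess methylcerium dichloride (THF, −78 °C) then adds from the β face, the α face being closed by the axial C6 alkoxide and C1H2, to give 25.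

## Further compounds

F1 | step 1 | ent-cis-4,4,10-trimethyloctal-7-en-1-one, (4aS,8aS) | C1[C@]2(C)C(=O)CCC(C)(C)[C@@H]2CC=C1
F2 | step 13 | (R)-3-[(tert-butyldimethylsilyloxy)methyl]pent-4-enal | C=C[C@H](CO[Si](C)(C)C(C)(C)C)CC=O
F3 | step 13 | 11-hydroxy-6α,7α-epoxy-8-ketone (aldol adduct, C11 epimers) | C=C[C@H](CO[Si](C)(C)C(C)(C)C)CC(O)[C@@H]1[C@@]2(C)CCCC(C)(C)[C@H]2[C@H]3O[C@H]3C1=O
F4 | step 13 | 6α,7α-epoxy-8α,11-diol (8β-methyl) | C=C[C@H](CO[Si](C)(C)C(C)(C)C)CC(O)[C@@H]1[C@@]2(C)CCCC(C)(C)[C@H]2[C@H]3O[C@H]3[C@@]1(C)O
F5 | step 13 | C11 O-phenyl thionocarbonate of F4 | C=C[C@H](CO[Si](C)(C)C(C)(C)C)CC(OC(=S)Oc4ccccc4)[C@@H]1[C@@]2(C)CCCC(C)(C)[C@H]2[C@H]3O[C@H]3[C@@]1(C)O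
F6 | step 15 | 6α-hydroxy-9β-[(R)-3-(tert-butyldimethylsilyloxymethyl)pent-4-enyl]-4,4,10-trimethyl-cis-decalin-8-one | C=C[C@H](CO[Si](C)(C)C(C)(C)C)CC[C@@H]1[C@@]2(C)CCCC(C)(C)[C@H]2[C@@H](O)CC1=O
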